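## Retrosynthetic overview

- The aryl ester C–O bond between the ring A carbonyl and O4 of ring B is cut. This gives 3-formyl-2-hydroxy-4-methoxy-6-methylbenzoic acid and the benzyl ester of 2,4-dihydroxy-3,6-dimethylbenzoic acid, and the benzyl group is removed in the last step.
- The strategy rests on ring B (C1 CO2H, C2 OH, C3 CH3, C4 O-aroyl, C5 H, C6 CH3). Its oxygens at C2 and C4 are meta to each other beside the C1 carboxyl, so adding two hydrogens turns it into a 2,4-dioxocyclohexane-1-carboxylate.
- That dione is cut at C1–C6 (Michael) and C2–C3 (Claisen). Dibenzyl malonate supplies C1, C2 and the ester, and (E)-hex-4-en-3-one supplies C3–C6 and both methyl groups.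
- Ring A is not built. Methyl orsellinate is 4-O-methylated, formylated at C3 under direction of the 2-hydroxyl, and hydrolysed.
- Ring order: ring B is the only ring formed. It is closed saturated in step 1 and aromatised in step 2.

Key step: step 1

Assumption: dione 4 is drawn in its triketo form. It should exist largely as enol tautomers and as a mixture of racemic diastereomers. The mixture is carried on unseparated because step 2 makes C1, C3 and C6 trigonal. The target has no stereocentre.

## Route

Step 1
Reactants: 1 dibenzyl malonate; 2 (E)-hex-4-en-3-one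
Product: 4 benzyl 3,6-dimethyl-2,4-dioxocyclohexane-1-carboxylate, via Michael adduct 3 (not isolated)
Conditions: NaOBn (1.0 M in BnOH, 1.1 equiv), BnOH–toluene, 0 °C → 80 °C; sodium enolate extracted into H2O, organic wash, then aq HCl, 0 °C
Reagents that add atoms: none
Why: Benzyloxide deprotonates 1, and the soft malonate anion adds 1,4 to the methyl-bearing β-carbon of 2, forming ring B bond C1–C6 and giving keto diester 3. Proton exchange then produces the enolate on the ethyl side of the ketone, whose carbon attacks one benzyl ester carbonyl and expels benzyloxide, forming bond C2–C3 in a Claisen (Dieckmann-type) acylation that is 6-(enolendo)-exo-trig and allowed by Baldwin's rules for enolates. This tandem Michael–Claisen annulation of a malonate with an alkyl propenyl ketone is the established way to dihydroresorcylates. The selectivity needed is regiochemical and is secured by the connectivity of 3, because the inner methylene enolate could close only a four-membered ring, and all earlier equilibria are drained by deprotonation of the acidic tricarbonyl product, hence the full equivalent of base. The three new sp3 centres (C1, C3, C6) are not controlled, since C1 and C3 are epimerisable and all three become sp2 in step 2. Matching the alkoxide to the ester makes transesterification degenerate, and extracting the sodium enolate into water frees it from benzyl alcohol before cold acidification.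

Step 2
Reactants: 4 benzyl 3,6-dimethyl-2,4-dioxocyclohexane-1-carboxylate
Product: 6 benzyl 2,4-dihydroxy-3,6-dimethylbenzoate, via 3-bromo dione 5 (not isolated)
Conditions: CuBr2 (2.1 equiv), LiBr (1 equiv), MeCN, rt → reflux
Reagents that add atoms: none
Why: This is oxidative aromatisation of a cyclohexane-1,3-dione by α-halogenation and dehydrohalogenation, in which CuBr2 brominates the enol at C3 to give 5, the bromine shifts to C5 through the C4–C5 enol (allylic shift), HBr is lost across C5–C6, the dienone tautomerises to the resorcylate, and the benzyl ester stays inert.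

Step 3
Reactants: 7 methyl 2,4-dihydroxy-6-methylbenzoate (methyl orsellinate)
Product: 8 methyl 2-hydroxy-4-methoxy-6-methylbenzoate
Conditions: MeI (1.05 equiv), K2CO3 (1.1 equiv), acetone, reflux
Reagents that add atoms: iodomethane (MeI), CI
Why: This Williamson etherification is selective for the 4-hydroxyl because the 2-hydroxyl is hydrogen-bonded to the adjacent ester carbonyl and shielded by it, so one equivalent of MeI should alkylate only the free phenol.

Step 4
Reactants: 8 methyl 2-hydroxy-4-methoxy-6-methylbenzoate
Product: 10 methyl 3-formyl-2-hydroxy-4-methoxy-6-methylbenzoate, via hydroxymethyl phenol 9 (not isolated)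
Conditions: MgCl2 (anhydrous, 2 equiv), Et3N (4 equiv), (CH2O)n (6 equiv), MeCN, reflux; aq HCl
Reagents that add atoms: paraformaldehyde (reacts as formaldehyde), C=O
Why: In this Casnati–Skattebøl ortho-formylation the magnesium phenoxide of the 2-hydroxyl delivers coordinated formaldehyde to its only free ortho position C3 (C1 carries the ester and C5 is para and out of reach), and the benzylic alkoxide of 9 is then oxidised by a second formaldehyde in an Oppenauer-type hydride transfer.

Step 5
Reactants: 10 methyl 3-formyl-2-hydroxy-4-methoxy-6-methylbenzoate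
Product: 11 3-formyl-2-hydroxy-4-methoxy-6-methylbenzoic acid
Conditions: conc. H2SO4, 0 °C → rt; poured onto ice
Reagents that add atoms: water, O
Why: This is acid hydrolysis of a di-ortho-substituted benzoate by unimolecular acyl–oxygen cleavage (AAC1), the known behaviour of hindered esters in concentrated H2SO4, which avoids the hot strong base that would endanger the aldehyde, while the protonated formyl group deactivates the ring toward sulfonation and ipso-protonation.

Step 6
Reactants: 11 3-formyl-2-hydroxy-4-methoxy-6-methylbenzoic acid; 6 benzyl 2,4-dihydroxy-3,6-dimethylbenzoate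
Product: 13 benzyl 4-[(3-formyl-2-hydroxy-4-methoxy-6-methylbenzoyl)oxy]-2-hydroxy-3,6-dimethylbenzoate, via mixed anhydride 12 (not isolated)
Conditions: (CF3CO)2O (4 equiv), toluene, rt; aqueous work-up
Reagents that add atoms: none
Why: In this depside esterification through a mixed trifluoroacetic anhydride, 12 transfers its hindered aroyl group to the free 4-hydroxyl of 6, the 2-hydroxyls of both partners are chelated to neighbouring carbonyls and crowded and should stay unacylated, and any aryl trifluoroacetate is hydrolysed on work-up.

Step 7
Reactants: 13 benzyl 4-[(3-formyl-2-hydroxy-4-methoxy-6-methylbenzoyl)oxy]-2-hydroxy-3,6-dimethylbenzoate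
Product: 14 baeomycesic acid
Conditions: H2 (1 atm), 10% Pd/C, EtOAc, rt, stopped after uptake of one equivalent of H2
Reagents that add atoms: none
Why: Catalytic hydrogenolysis of the benzylic ester C–O bond should be much faster than reduction of the electron-rich, hydrogen-bonded aryl aldehyde when hydrogen uptake is limited, and it leaves the aryl ester and the methyl ether untouched.

## Compound list

1 | dibenzyl malonate | O=C(CC(=O)OCc1ccccc1)OCc1ccccc1 | starting material
2 | (E)-hex-4-en-3-one | CCC(=O)/C=C/C | starting material
3 | dibenzyl 2-(4-oxohexan-2-yl)propanedioate (racemic Michael adduct, not isolated) | CCC(=O)CC(C)C(C(=O)OCc1ccccc1)C(=O)OCc1ccccc1 | intermediate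
4 | benzyl 3,6-dimethyl-2,4-dioxocyclohexane-1-carboxylate (mixture of epimers and enol tautomers) | O=C(OCc1ccccc1)C1C(C)CC(=O)C(C)C1=O | intermediate
5 | benzyl 3-bromo-3,6-dimethyl-2,4-dioxocyclohexane-1-carboxylate (mixture of epimers, not isolated) | O=C(OCc1ccccc1)C1C(C)CC(=O)C(C)(Br)C1=O | intermediate
6 | benzyl 2,4-dihydroxy-3,6-dimethylbenzoate | Cc1cc(O)c(C)c(O)c1C(=O)OCc1ccccc1 | intermediate
7 | methyl 2,4-dihydroxy-6-methylbenzoate (methyl orsellinate) | COC(=O)c1c(C)cc(O)cc1O | starting material
8 | methyl 2-hydroxy-4-methoxy-6-methylbenzoate | COc1cc(C)c(C(=O)OC)c(O)c1 | intermediate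
9 | methyl 2-hydroxy-3-(hydroxymethyl)-4-methoxy-6-methylbenzoate (not isolated) | COc1cc(C)c(C(=O)OC)c(O)c1CO | intermediate
10 | methyl 3-formyl-2-hydroxy-4-methoxy-6-methylbenzoate | COc1cc(C)c(C(=O)OC)c(O)c1C=O | intermediate
11 | 3-formyl-2-hydroxy-4-methoxy-6-methylbenzoic acid | COc1cc(C)c(C(=O)O)c(O)c1C=O | intermediate
12 | 3-formyl-2-hydroxy-4-methoxy-6-methylbenzoic trifluoroacetic anhydride (not isolated) | COc1cc(C)c(C(=O)OC(=O)C(F)(F)F)c(O)c1C=O | intermediate
13 | benzyl 4-[(3-formyl-2-hydroxy-4-methoxy-6-methylbenzoyl)oxy]-2-hydroxy-3,6-dimethylbenzoate (benzyl baeomycesate) | COc1cc(C)c(C(=O)Oc2cc(C)c(C(=O)OCc3ccccc3)c(O)c2C)c(O)c1C=O | intermediate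
14 | baeomycesic acid | COc1cc(C)c(C(=O)Oc2cc(C)c(C(=O)O)c(O)c2C)c(O)c1C=O | target

## Step count

Total step count: 7.
Longest linear sequence: 5 (steps 3, 4, 5, 6, 7). The ring B arm (steps 1, 2) joins at step 6.

## Steps most likely to fail

**Step 2 (aromatisation).** Three things may go wrong:
- Bromination may run on into the electron-rich ring at C5 once the resorcinol has formed.
- HBr loss from the tertiary C3 bromide may stall.
- The HBr released at reflux may attack the benzyl ester.

The fallback sets out from 4 and comes back at 6, and it removes the two hydrogens without any halogen electrophile.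
- Dione 4 is converted into its dianion (LiN(iPr)2, 2.2 equiv, THF, −78 °C).
- The dianion reacts at the last-formed, ester-stabilised C1 carbanion with PhSeCl to give benzyl 3,6-dimethyl-2,4-dioxo-1-(phenylselanyl)cyclohexane-1-carboxylate F1.
- H2O2 in CH2Cl2 at 0 °C oxidises this to benzyl 3,6-dimethyl-2,4-dioxo-1-(phenylseleninyl)cyclohexane-1-carboxylate F2.
- The syn elimination of F2 can take only the C6 hydrogen, and the resulting C1=C6 enedione tautomerises to 6.

**Step 7 (hydrogenolysis).** Reduction of the formyl group to hydroxymethyl or methyl on palladium may compete with cleavage of the benzyl ester. The fallback sets out from 6 and comes back at 14, and it moves the hydrogenation to a stage where no aldehyde is present.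
- Ester 6 is hydrogenolysed (H2, Pd/C, EtOAc) to 2,4-dihydroxy-3,6-dimethylbenzoic acid F3.
- The carboxylate alone is alkylated with allyl bromide and KHCO3 in DMF at rt to give allyl 2,4-dihydroxy-3,6-dimethylbenzoate F4.
- F4 is acylated at its 4-hydroxyl by mixed anhydride 12, made from 11 as in step 6. This gives allyl 4-[(3-formyl-2-hydroxy-4-methoxy-6-methylbenzoyl)oxy]-2-hydroxy-3,6-dimethylbenzoate F5.
- A Tsuji–Trost deallylation follows (catalytic Pd(PPh3)4 as the zerovalent palladium source, sodium p-toluenesulfinate, THF–MeOH, rt, then dilute HCl). It releases 14 under non-reducing, near-neutral conditions.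

**Step 4 (formylation).** The reaction may be slow or stall because the magnesium phenoxide is tied up in a chelate with the ester carbonyl and C3 is crowded between two oxygens. Prolonged heating may also cause O-methoxymethylation. The fallback sets out from 7 and comes back at 10, bypassing 8 by reversing the order of formylation and methylation.
- A Rieche formylation of 7 (Cl2CHOMe, TiCl4, CH2Cl2, −10 → 0 °C) is steered to C3 by titanium binding to the flanking hydroxyls.
- It gives methyl 3-[chloro(methoxy)methyl]-2,4-dihydroxy-6-methylbenzoate F6.
- Aqueous HCl work-up hydrolyses F6 to methyl 3-formyl-2,4-dihydroxy-6-methylbenzoate F7, and chromatographic purification is foreseen.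
- One equivalent of MeI with K2CO3 in acetone then methylates the 4-hydroxyl to give 10. The 2-hydroxyl is chelated on both sides by the ester and the aldehyde.

## Further compounds

F1 | step 2 | benzyl 3,6-dimethyl-2,4-dioxo-1-(phenylselanyl)cyclohexane-1-carboxylate | O=C(OCc1ccccc1)C1([Se]c2ccccc2)C(C)CC(=O)C(C)C1=O
F2 | step 2 | benzyl 3,6-dimethyl-2,4-dioxo-1-(phenylseleninyl)cyclohexane-1-carboxylate | O=C(OCc1ccccc1)C1([Se](=O)c2ccccc2)C(C)CC(=O)C(C)C1=O
F3 | step 7 | 2,4-dihydroxy-3,6-dimethylbenzoic acid | Cc1cc(O)c(C)c(O)c1C(=O)O
F4 | step 7 | allyl 2,4-dihydroxy-3,6-dimethylbenzoate | C=CCOC(=O)c1c(C)cc(O)c(C)c1O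
F5 | step 7 | allyl 4-[(3-formyl-2-hydroxy-4-methoxy-6-methylbenzoyl)oxy]-2-hydroxy-3,6-dimethylbenzoate | COc1cc(C)c(C(=O)Oc2cc(C)c(C(=O)OCC=C)c(O)c2C)c(O)c1C=O
F6 | step 4 | methyl 3-[chloro(methoxy)methyl]-2,4-dihydroxy-6-methylbenzoate | COC(Cl)c1c(O)cc(C)c(C(=O)OC)c1O
F7 | step 4 | methyl 3-formyl-2,4-dihydroxy-6-methylbenzoate | COC(=O)c1c(C)cc(O)c(C=O)c1O
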